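The route rests on cutting the C2–C1' bond that joins the pyran ring to ring B. C2, the only stereocentre, is benzylic and bonded to the ring oxygen O1, so it can be stored as a racemic 2-ethoxy acetal. Ionisation gives a planar benzopyrylium, stabilised by the 5- and 7-methoxy groups of ring A, and a chiral boron ate complex hands the 4-methoxyphenyl group to one face of C2. One operation thus attaches ring B and fixes the (S) centre from racemic material. The precursor is racemic 2-ethoxy-5,7-dimethoxy-6-prenyl-2H-chromene, reached from 3,5-dimethoxyphenol through the corresponding 6-prenylcoumarin; a diimide reduction of C3=C4 finishes the route.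

Key step: step 7

Remark on the chemistry: the chiral promoter of step 7 is taken to be a tartaric acid monoamide that keeps one free carboxylic acid (its diol binds boron, the acid is the Brønsted site, and a diamide would lack that site). Which antipode gives (S) is not predicted here, so the sense of induction is to be assigned on the first run and the antipode that gives the (S)-2-aryl-2H-chromene used, both being equally accessible from the two tartaric acids. "Prenyl" means 3-methylbut-2-enyl throughout.

Step 1
Reactants: 1 3,5-dimethoxyphenol
Product: 2 (3,5-dimethoxyphenoxy)triisopropylsilane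
Conditions: i-Pr3SiCl, imidazole, DMF, rt
Reagents that add atoms: triisopropylsilyl chloride CC(C)[Si](Cl)(C(C)C)C(C)C
Why: Imidazole-promoted O-silylation of a phenol is routine, and the bulky, weakly coordinating silyl ether screens the two ring positions next to it so that the later metalation is steered to the carbon between the two methoxy groups.

Step 2
Reactants: 2 (3,5-dimethoxyphenoxy)triisopropylsilane; 3 prenyl bromide
Product: 7 3,5-dimethoxy-4-prenylphenol, via aryllithium 4 (not isolated), via arylcopper 5 (not isolated), via prenylated silyl ether 6 (not isolated)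
Conditions: n-BuLi, THF, 0 °C to rt; CuBr·SMe2, −78 to −30 °C; 3, −78 °C to rt; then n-Bu4NF (TBAF), same flask, 0 °C to rt; aq NH4Cl
Reagents that add atoms: none
Why: Directed ortho-metalation should place lithium on the carbon flanked by both methoxy groups (as in 1,3-dimethoxybenzene), the derived arylcopper should couple with prenyl bromide at the primary carbon (SN2 allylation, the SN2' path would build a quaternary centre), and fluoride desilylation in the same flask frees the phenol, which also makes separation from any unprenylated phenol easy.

Step 3
Reactants: 7 3,5-dimethoxy-4-prenylphenol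
Product: 9 2-hydroxy-4,6-dimethoxy-5-prenylbenzaldehyde, via salicyl alcohol 8 (not isolated)
Conditions: MgCl2, Et3N, (CH2O)n, MeCN, reflux; aq HCl work-up
Reagents that add atoms: paraformaldehyde (as formaldehyde) C=O
Why: In this magnesium-mediated ortho-formylation (Casnati–Skattebøl reaction) the magnesium phenoxide delivers formaldehyde only to an ortho carbon and a second formaldehyde oxidises the salicyl alcohol by hydride transfer, while the two ortho positions are equivalent by symmetry and the para position is blocked by the prenyl group.

Step 4
Reactants: 9 2-hydroxy-4,6-dimethoxy-5-prenylbenzaldehyde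
Product: 12 5,7-dimethoxy-6-prenylcoumarin, via (E)-cinnamate ester 10 (not isolated), via (Z)-cinnamate ester 11 (not isolated)
Conditions: Ph3P=CHCO2Et, N,N-diethylaniline, reflux, N2
Reagents that add atoms: ethyl (triphenylphosphoranylidene)acetate CCOC(=O)C=P(c1ccccc1)(c1ccccc1)c1ccccc1
Why: Wittig olefination with a stabilised ylide gives the cinnamate, which at this temperature equilibrates to the Z isomer and lactonises onto the free phenol, a standard one-pot coumarin synthesis that closes the pyran ring (C3=C4 by olefination, O1–C2 by acyl substitution) and leaves the C-prenyl group alone because no hydroxyl sits next to it.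

Step 5
Reactants: 12 5,7-dimethoxy-6-prenylcoumarin
Product: 13 5,7-dimethoxy-6-prenyl-2H-chromen-2-ol (racemic lactol)
Conditions: i-Bu2AlH (1.1 equiv), CH2Cl2, −78 °C; aq potassium sodium tartrate
Reagents that add atoms: none
Why: Partial reduction of a lactone to the lactol with one equivalent of i-Bu2AlH at −78 °C is standard, neither alkene nor the aryl ethers react, and the crude lactol is carried on at once because it can open to the hydroxy enal.

Step 6
Reactants: 13 5,7-dimethoxy-6-prenyl-2H-chromen-2-ol
Product: 14 2-ethoxy-5,7-dimethoxy-6-prenyl-2H-chromene (racemic)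
Conditions: EtOH, PPTS (cat.), 4 Å MS, 0 °C to rt; Et3N quench; Et3N-deactivated silica
Reagents that add atoms: ethanol CCO
Why: Acid-catalysed exchange of the hemiacetal hydroxyl for ethoxy (lactol-to-acetal conversion) is easy here because the 5- and 7-methoxy donors labilise the C2–O bond, and the mild pyridinium acid leaves the prenyl group intact while giving a racemic acetal whose configuration is irrelevant.

Step 7
Reactants: 14 2-ethoxy-5,7-dimethoxy-6-prenyl-2H-chromene (racemic); 15 4-methoxyphenylboronic acid
Product: 18 (S)-5,7-dimethoxy-2-(4-methoxyphenyl)-6-prenyl-2H-chromene, via diethyl 4-methoxyphenylboronate 16 (not isolated), via benzopyrylium cation 17 (not isolated)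
Conditions: 15, EtOH/toluene, azeotropic evaporation (gives 16 in the flask); then 14, 4-(dibenzylamino)-2,3-dihydroxy-4-oxobutanoic acid (tartaric acid monoamide, single antipode, 10 mol%), Yb(OTf)3 (5 mol%), EtOAc, −20 to 4 °C, dark
Reagents that add atoms: none
Why: Boronate 16 exchanges its ethoxy groups for the diol of the tartaric acid monoamide to give a more Lewis-acidic chiral dioxaborolane with a pendant carboxylic acid, and this, helped by Yb(OTf)3, ionises acetal 14 to the planar cation 17 while ethoxide passes to boron, so both enantiomers of 14 converge on one ion pair. The chiral aryl ate complex then transfers the 4-methoxyphenyl group to C2 inside the contact ion pair, which is the known chiral Brønsted acid/Lewis acid co-catalysed addition of aryl and alkenyl boronates to 2-ethoxy-2H-chromene acetals. No ring closes, since the pyran ring is already in place and only the C2–C1' bond forms. The new stereocentre C2 is set by catalyst control, the chiral ligand on boron exposing one face of the cation, and the antipode of the catalyst is chosen to give (S). The step needs enantiofacial selectivity and C2 over C4 regioselectivity: the first should come from the tight ion pair, which the easy low-temperature ionisation provided by the 5- and 7-methoxy groups favours, and the second from delivery next to O1, where ethoxide left, with the peri 5-methoxy group hindering C4. The nearly neutral conditions should leave the prenyl group untouched, and the electron-rich aryl group migrates readily from boron.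

Step 8
Reactants: 18 (S)-5,7-dimethoxy-2-(4-methoxyphenyl)-6-prenyl-2H-chromene
Product: 19 (S)-5,7-dimethoxy-2-(4-methoxyphenyl)-6-prenylchroman
Conditions: 2-O2NC6H4SO2NHNH2 (NBSH), Et3N, CH2Cl2, rt, dark; 18 used promptly after step 7
Reagents that add atoms: none
Why: Diimide reduction transfers two hydrogens through a cyclic transition state at a rate that falls steeply with alkene substitution, so the cis-disubstituted C3=C4 bond should be saturated while the trisubstituted prenyl alkene stays, and with no metal present the allylic and benzylic C2–O1 bond and the configuration at C2 are not touched.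

Compound list
1 | 3,5-dimethoxyphenol | COc1cc(O)cc(OC)c1 | starting material
2 | (3,5-dimethoxyphenoxy)triisopropylsilane | COc1cc(O[Si](C(C)C)(C(C)C)C(C)C)cc(OC)c1 | intermediate
3 | prenyl bromide (1-bromo-3-methylbut-2-ene) | CC(C)=CCBr | starting material
4 | [2,6-dimethoxy-4-(triisopropylsilyloxy)phenyl]lithium (not isolated) | [Li]c1c(OC)cc(O[Si](C(C)C)(C(C)C)C(C)C)cc1OC | intermediate
5 | [2,6-dimethoxy-4-(triisopropylsilyloxy)phenyl]copper (not isolated) | [Cu]c1c(OC)cc(O[Si](C(C)C)(C(C)C)C(C)C)cc1OC | intermediate
6 | (3,5-dimethoxy-4-prenylphenoxy)triisopropylsilane (not isolated) | COc1cc(O[Si](C(C)C)(C(C)C)C(C)C)cc(OC)c1CC=C(C)C | intermediate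
7 | 3,5-dimethoxy-4-prenylphenol | COc1cc(O)cc(OC)c1CC=C(C)C | intermediate
8 | 2-(hydroxymethyl)-3,5-dimethoxy-4-prenylphenol (as its magnesium salt, not isolated) | OCc1c(O)cc(OC)c(CC=C(C)C)c1OC | intermediate
9 | 2-hydroxy-4,6-dimethoxy-5-prenylbenzaldehyde | O=Cc1c(O)cc(OC)c(CC=C(C)C)c1OC | intermediate
10 | ethyl (E)-3-(2-hydroxy-4,6-dimethoxy-5-prenylphenyl)prop-2-enoate (not isolated) | CCOC(=O)/C=C/c1c(O)cc(OC)c(CC=C(C)C)c1OC | intermediate
11 | ethyl (Z)-3-(2-hydroxy-4,6-dimethoxy-5-prenylphenyl)prop-2-enoate (not isolated) | CCOC(=O)/C=C\c1c(O)cc(OC)c(CC=C(C)C)c1OC | intermediate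
12 | 5,7-dimethoxy-6-prenylcoumarin (5,7-dimethoxy-6-prenyl-2H-chromen-2-one) | COc1cc2oc(=O)ccc2c(OC)c1CC=C(C)C | intermediate
13 | 5,7-dimethoxy-6-prenyl-2H-chromen-2-ol (racemic) | OC1C=Cc2c(cc(OC)c(CC=C(C)C)c2OC)O1 | intermediate
14 | 2-ethoxy-5,7-dimethoxy-6-prenyl-2H-chromene (racemic) | CCOC1C=Cc2c(cc(OC)c(CC=C(C)C)c2OC)O1 | intermediate
15 | 4-methoxyphenylboronic acid | COc1ccc(B(O)O)cc1 | starting material
16 | diethyl 4-methoxyphenylboronate (not isolated) | CCOB(OCC)c1ccc(OC)cc1 | intermediate
17 | 5,7-dimethoxy-6-prenyl-1-benzopyrylium cation (not isolated) | COc1cc2[o+]cccc2c(OC)c1CC=C(C)C | intermediate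
18 | (S)-5,7-dimethoxy-2-(4-methoxyphenyl)-6-prenyl-2H-chromene | COc1ccc([C@@H]2C=Cc3c(cc(OC)c(CC=C(C)C)c3OC)O2)cc1 | intermediate
19 | (S)-5,7-dimethoxy-2-(4-methoxyphenyl)-6-prenylchroman | COc1ccc([C@@H]2CCc3c(cc(OC)c(CC=C(C)C)c3OC)O2)cc1 | target

Total step count: 8
Longest linear sequence: 8 steps (1 to 19); boronic acid 15 enters at step 7 without steps of its own.

Steps most likely to fail

1. Step 7. Enantiofacial control may be lost, because the benzopyrylium carrying two methoxy donors is long-lived and can drift out of the chiral contact ion pair and be arylated without guidance from the catalyst; aryl delivery to C4 and erosion of the product's configuration by reversible ring opening are further leaks. The fallback leaves the route at aldehyde 9 and returns at target 19, setting C2 by reagent-controlled ketone reduction and invertive ring closure. Claisen–Schmidt condensation of 9 with purchased 4'-methoxyacetophenone (KOH, EtOH) should give the chalcone (E)-3-(2-hydroxy-4,6-dimethoxy-5-prenylphenyl)-1-(4-methoxyphenyl)prop-2-en-1-one F1. Hydrogenation with RhCl(PPh3)3 (H2, benzene/EtOH), which saturates the disubstituted enone alkene and spares the trisubstituted one, should give the dihydrochalcone 3-(2-hydroxy-4,6-dimethoxy-5-prenylphenyl)-1-(4-methoxyphenyl)propan-1-one F2. Corey–Bakshi–Shibata reduction ((S)-2-methyl-CBS-oxazaborolidine, BH3·SMe2 in excess to allow for the phenol, THF) should give the benzylic alcohol (R)-2-[3-hydroxy-3-(4-methoxyphenyl)propyl]-3,5-dimethoxy-4-prenylphenol F3. Mitsunobu etherification (PPh3, DIAD, THF, 0 °C) then closes the O1–C2 bond with inversion and should give 19 as the (S) enantiomer.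

2. Step 2. Metalation may occur next to the silyloxy group instead of between the two methoxy groups, or stay incomplete, so that regioisomeric or unprenylated phenols accumulate. The fallback installs the hydroxyl after the prenyl group; it sets out from prenyl bromide 3 and purchased 1,3-dimethoxybenzene and returns at phenol 7. Lithiation of 1,3-dimethoxybenzene at its single doubly activated position (n-BuLi, THF, 0 °C to rt) and alkylation with 3 should give 1,3-dimethoxy-2-prenylbenzene F4. Sterically governed C–H borylation ([Ir(OMe)(cod)]2, 4,4'-di-tert-butyl-2,2'-bipyridine, B2pin2, THF, 60–80 °C) at the only ring C–H without an ortho substituent should give the pinacol boronate 2-(3,5-dimethoxy-4-prenylphenyl)-4,4,5,5-tetramethyl-1,3,2-dioxaborolane F5. Oxidation with NaBO3·4H2O (THF/H2O, rt), which does not epoxidise the alkene, then gives 7.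

3. Step 5. The aluminium-bound reduction adduct may collapse and take up a second hydride (over-reduction to the ring-opened allylic alcohol), or the freed lactol may open to the hydroxy enal and isomerise from Z to E during work-up. The fallback traps the adduct before it is set free (reductive acetylation); it sets out from coumarin 12 and returns at acetal 14 without passing through 13. Treatment with i-Bu2AlH (CH2Cl2, −78 °C) followed by pyridine, DMAP and Ac2O at −78 °C should give 5,7-dimethoxy-6-prenyl-2H-chromen-2-yl acetate F6 as a racemate. Brief exposure to EtOH with PPTS then exchanges acetate for ethoxy at C2 and gives 14.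

Further compounds
F1 | step 7 | (E)-3-(2-hydroxy-4,6-dimethoxy-5-prenylphenyl)-1-(4-methoxyphenyl)prop-2-en-1-one | COc1ccc(C(=O)/C=C/c2c(O)cc(OC)c(CC=C(C)C)c2OC)cc1
F2 | step 7 | 3-(2-hydroxy-4,6-dimethoxy-5-prenylphenyl)-1-(4-methoxyphenyl)propan-1-one | COc1ccc(C(=O)CCc2c(O)cc(OC)c(CC=C(C)C)c2OC)cc1
F3 | step 7 | (R)-2-[3-hydroxy-3-(4-methoxyphenyl)propyl]-3,5-dimethoxy-4-prenylphenol | COc1ccc([C@H](O)CCc2c(O)cc(OC)c(CC=C(C)C)c2OC)cc1
F4 | step 2 | 1,3-dimethoxy-2-prenylbenzene | COc1cccc(OC)c1CC=C(C)C
F5 | step 2 | 2-(3,5-dimethoxy-4-prenylphenyl)-4,4,5,5-tetramethyl-1,3,2-dioxaborolane | COc1cc(B2OC(C)(C)C(C)(C)O2)cc(OC)c1CC=C(C)C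
F6 | step 5 | 5,7-dimethoxy-6-prenyl-2H-chromen-2-yl acetate (racemic) | CC(=O)OC1C=Cc2c(cc(OC)c(CC=C(C)C)c2OC)O1
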